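## Retrosynthetic overview
1. The O1–C2 and C3–OH bonds of ring C are cut together. This leads from the (2R,3R)-dihydroflavonol, as its 3',4'-bis-TBS ether (TBS = tert-butyldimethylsilyl), back to an achiral 2',6'-dihydroxychalcone.
2. In the forward direction this is one flask. A chalcone-isomerase-type 6-endo oxa-Michael closure is followed by flavanone-3-hydroxylase-type oxygen transfer from a chiral oxaziridine to the ring-closed enolate. Both stereocentres arise here by dynamic kinetic resolution, and fluoride then frees the catechol.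
3. The chalcone comes from a Claisen–Schmidt union of 4-O-prenylphloroacetophenone (ring A) and bis-TBS protocatechualdehyde (ring B).
4. These come from phloroacetophenone plus prenyl bromide, and from 3,4-dihydroxybenzaldehyde plus TBSCl.
5. Ring order: rings A and B are bought. Ring C is the only ring formed, in the last step.

Assumption: the SMILES decodes to (2R,3R), the trans series of natural (+)-taxifolin, so the target is 7-O-prenyl-(+)-taxifolin.
Assumption: any 7 that closes to its racemic flavanone on handling is carried along, because the base in step 4 reopens it to 8.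

## Route

Step 1
Reactants: 1 2,4,6-trihydroxyacetophenone (dried); 2 prenyl bromide
Product: 3 2,6-dihydroxy-4-prenyloxyacetophenone
Conditions: K2CO3 (1.05 equiv), acetone, reflux, 6 h
Reagents that add atoms: none
Why: Williamson ether synthesis: the 4-OH is the most acidic phenol and the only one not hydrogen-bonded to the carbonyl group, so one equivalent of weak base in acetone puts a single prenyl group on O-4 (no stereocentre formed).

Step 2
Reactants: 4 3,4-dihydroxybenzaldehyde
Product: 5 3,4-bis(tert-butyldimethylsilyloxy)benzaldehyde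
Conditions: TBSCl (2.4 equiv), imidazole (5 equiv), DMF, 0 °C to rt
Reagents that add atoms: TBSCl (tert-butyldimethylsilyl chloride), CC(C)(C)[Si](C)(C)Cl
Why: Standard imidazole-promoted silyl ether formation: the TBS groups shield the oxidation-prone catechol from the later oxygen-transfer reagent, survive amide bases, and leave with fluoride under conditions that spare the acid-labile prenyl ether.

Step 3
Reactants: 3 2,6-dihydroxy-4-prenyloxyacetophenone; 5 3,4-bis(tert-butyldimethylsilyloxy)benzaldehyde
Product: 7 (E)-2',6'-dihydroxy-4'-prenyloxy-3,4-bis(TBSO)chalcone, via trilithium aldolate 6 (not isolated)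
Conditions: LiN(SiMe3)2 (3.3 equiv), THF, −78 to −10 °C; then 5, −78 °C to rt, 12 h; cold 1 M HCl
Reagents that add atoms: none
Why: Claisen–Schmidt aldol condensation on the polyanion: the non-nucleophilic amide base removes both phenol protons and one methyl proton, the lithium enolate adds to 5, and E1cB loss of hydroxide from 6 gives the conjugated E-enone, whereas aqueous KOH would strip the aryl silyl ethers.

Step 4
Reactants: 7 (E)-2',6'-dihydroxy-4'-prenyloxy-3,4-bis(TBSO)chalcone
Product: 11 (2R,3R)-7-O-prenyltaxifolin (target), via disodium chalcone bis-phenoxide 8 (not isolated), via disodium (2S)-flavanone enolate 9 (not isolated), via (2R,3R)-bis-TBS dihydroflavonol 10 (not isolated)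
Conditions: NaN(SiMe3)2 (2.05 equiv), THF, −78 to 0 °C; (+)-(camphorylsulfonyl)oxaziridine (1.2 equiv) by syringe pump over 4 h, 0 °C; AcOH; then KHF2 (4 equiv), MeOH, rt
Reagents that add atoms: (+)-(2R,8aS)-10-(camphorylsulfonyl)oxaziridine, CC1(C)[C@@H]2CC[C@]13CS(=O)(=O)N4O[C@@]34C2 (gives the C3 oxygen)
Why: Proposed new method: with every acidic proton removed, achiral 8 can only shuttle by reversible 6-endo-trig oxa-Michael addition (the chalcone isomerase step) to both enantiomers of enolate 9, whose fast E1cB reopening keeps them in Curtin–Hammett equilibrium while the slowly fed, alkene-inert N-sulfonyloxaziridine transfers oxygen (the flavanone 3-hydroxylase step) anti to the C2 aryl group and, by the facial preference it shows for sodium enolates of 1-tetralone-type ketones, to the C3 Re face, a combination that only (2S)-9 offers, so C2 (R) and C3 (R, trans) are fixed together in a dynamic kinetic resolution; the closest known reactions are the Davis asymmetric enolate hydroxylation (established on chroman-4-one enolates) and the cyclisation–hydroxylation pathway put forward for the Algar–Flynn–Oyamada reaction, and the closing KHF2 cleavage of phenolic TBS ethers is standard and too mild to epimerise C2 or C3.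

## Compound list
1 | 2,4,6-trihydroxyacetophenone (phloroacetophenone) | CC(=O)c1c(O)cc(O)cc1O | starting material
2 | prenyl bromide (1-bromo-3-methylbut-2-ene) | CC(C)=CCBr | starting material
3 | 1-[2,6-dihydroxy-4-(3-methylbut-2-enyloxy)phenyl]ethanone | CC(=O)c1c(O)cc(OCC=C(C)C)cc1O | intermediate
4 | 3,4-dihydroxybenzaldehyde | O=Cc1ccc(O)c(O)c1 | starting material
5 | 3,4-bis(tert-butyldimethylsilyloxy)benzaldehyde | O=Cc1ccc(O[Si](C)(C)C(C)(C)C)c(O[Si](C)(C)C(C)(C)C)c1 | intermediate
6 | trilithium salt of racemic 3-[3,4-bis(TBSO)phenyl]-1-[2,6-dihydroxy-4-(3-methylbut-2-enyloxy)phenyl]-3-hydroxypropan-1-one (not isolated) | CC(C)=CCOc1cc([O-])c(C(=O)CC([O-])c2ccc(O[Si](C)(C)C(C)(C)C)c(O[Si](C)(C)C(C)(C)C)c2)c([O-])c1.[Li+].[Li+].[Li+] | intermediate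
7 | (E)-1-[2,6-dihydroxy-4-(3-methylbut-2-enyloxy)phenyl]-3-[3,4-bis(tert-butyldimethylsilyloxy)phenyl]prop-2-en-1-one | CC(C)=CCOc1cc(O)c(C(=O)/C=C/c2ccc(O[Si](C)(C)C(C)(C)C)c(O[Si](C)(C)C(C)(C)C)c2)c(O)c1 | intermediate
8 | disodium 2',6'-bis-phenoxide of 7, achiral resting state (not isolated) | CC(C)=CCOc1cc([O-])c(C(=O)/C=C/c2ccc(O[Si](C)(C)C(C)(C)C)c(O[Si](C)(C)C(C)(C)C)c2)c([O-])c1.[Na+].[Na+] | intermediate
9 | disodium (2S)-2-[3,4-bis(TBSO)phenyl]-7-(3-methylbut-2-enyloxy)-2H-chromene-4,5-diolate, the matched enolate, in fast exchange with its mirror image through 8 (not isolated) | CC(C)=CCOc1cc([O-])c2c(c1)O[C@H](c1ccc(O[Si](C)(C)C(C)(C)C)c(O[Si](C)(C)C(C)(C)C)c1)C=C2[O-].[Na+].[Na+] | intermediate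
10 | (2R,3R)-2-[3,4-bis(TBSO)phenyl]-3,5-dihydroxy-7-(3-methylbut-2-enyloxy)chroman-4-one, trans (not isolated) | CC(C)=CCOc1cc(O)c2c(c1)O[C@H](c1ccc(O[Si](C)(C)C(C)(C)C)c(O[Si](C)(C)C(C)(C)C)c1)[C@@H](O)C2=O | intermediate
11 | (2R,3R)-2-(3,4-dihydroxyphenyl)-3,5-dihydroxy-7-(3-methylbut-2-enyloxy)chroman-4-one (7-O-prenyl-(+)-taxifolin) | CC(C)=CCOc1cc(O)c2c(c1)O[C@H](c1ccc(O)c(O)c1)[C@@H](O)C2=O | target

## Totals and risks
Total step count: 4. Longest linear sequence: 3 (steps 1, 3, 4, or steps 2, 3, 4).

**Step 4 (highest risk).**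
- The ee may be low if oxygen transfer outruns reopening of 9 or if the reagent's facial bias is weak.
- The sense of induction rests on analogy. The (−)-reagent is equally available if the sense proves opposite.
- The electron-rich ring A phenoxide may be oxidised.
- Ring closure may be too slow at 0 °C.

The fallback sets out from 7 and comes back at 11. Both ortho phenols of 7 are silylated (TBSOTf, 2,6-lutidine, CH2Cl2, 0 °C) to give the tetrasilyl chalcone F1. Juliá–Colonna epoxidation (poly-L-leucine, urea–H2O2, DBU, THF) is a nucleophilic oxidation that ignores the prenyl alkene, and it gives the trans-(2R,3S)-epoxy ketone F2. Et3N·3HF in THF then removes all four silyl groups. The freed 2'-phenol opens the benzylic epoxide carbon in the 6-endo mode with inversion while the Cα–O bond is kept, which gives 11 directly.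

**Step 3.**
- Trianion formation may be incomplete.
- The hydroxide expelled in the flask may remove silyl groups.
- The product may cyclise on work-up.

The fallback sets out from 3 and 5 and comes back at 8. Pyrrolidine and AcOH (30 mol % each) in toluene over 4 Å sieves at 60 °C join the two partners by an enamine aldol condensation under near-neutral conditions. Spontaneous oxa-Michael closure gives racemic 3',4'-bis-O-TBS-7-O-prenyleriodictyol F3. NaN(SiMe3)2 in step 4 deprotonates it to racemic 9, which reopens to 8, so the stereoconvergent key step accepts it unchanged.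

**Step 1.**
- C-prenylation of the ambident phloroglucinol phenoxide may compete.
- Double O-alkylation may occur.

The fallback sets out from 1 and comes back at 3. It is a Mitsunobu etherification with prenol (3-methylbut-2-en-1-ol), PPh3 and DIAD in THF at 0 °C. This activates the alcohol instead of the phenoxide, so no free ambident anion is present. Only the most acidic, unchelated 4-OH couples. This fallback makes no new compound (F0).

## Further compounds
F1 | step 4 | (E)-1-[2,6-bis(tert-butyldimethylsilyloxy)-4-(3-methylbut-2-enyloxy)phenyl]-3-[3,4-bis(tert-butyldimethylsilyloxy)phenyl]prop-2-en-1-one | CC(C)=CCOc1cc(O[Si](C)(C)C(C)(C)C)c(C(=O)/C=C/c2ccc(O[Si](C)(C)C(C)(C)C)c(O[Si](C)(C)C(C)(C)C)c2)c(O[Si](C)(C)C(C)(C)C)c1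
F2 | step 4 | [(2R,3S)-3-[3,4-bis(tert-butyldimethylsilyloxy)phenyl]oxiran-2-yl][2,6-bis(tert-butyldimethylsilyloxy)-4-(3-methylbut-2-enyloxy)phenyl]methanone | CC(C)=CCOc1cc(O[Si](C)(C)C(C)(C)C)c(C(=O)[C@@H]2O[C@H]2c3ccc(O[Si](C)(C)C(C)(C)C)c(O[Si](C)(C)C(C)(C)C)c3)c(O[Si](C)(C)C(C)(C)C)c1
F3 | step 3 | racemic 2-[3,4-bis(tert-butyldimethylsilyloxy)phenyl]-5-hydroxy-7-(3-methylbut-2-enyloxy)chroman-4-one | CC(C)=CCOc1cc(O)c2c(c1)OC(c1ccc(O[Si](C)(C)C(C)(C)C)c(O[Si](C)(C)C(C)(C)C)c1)CC2=O
F0 | step 1 | none | none
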